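All runs were computed on assumed constants; the scatter is artificial.

A leftover opens the case: in birch, substrate and target leave 22.1 % of the charge uncounted at 0.417 min, and still 21.9 % at 5.00 min.

| flask | substrate | partner | remark | time |
|---|---|---|---|---|
| birch | 38 mM | 3 equiv | run made earlier |  |
| oak | 76 mM | 3 equiv | run made earlier |  |
| ochre | 38 mM (in portions, 2, over 4.0 min) | 3.00 equiv | first portion at the start, last at 4.0 min | 5.0 min |
| red | 38 mM | 3.00 equiv (fed, over 4.0 min) | all else is in the flask from the start; the feed brings no volume worth counting | 5.0 min |
| amber | 38 mM (fed, over 4.0 min) | 3.00 equiv | all else is in the flask from the start; the feed brings no volume worth counting | 5.0 min |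
| grey | 38 mM | 3.00 equiv | everything together at the start | 5.0 min |

birch run (percent of the substrate charged)

| time / min | target / % | substrate / % |
|---|---|---|
| 0.417 | 27.2 | 50.7 |
| 1.00 | 47.5 | 29.4 |
| 2.00 | 65.8 | 12.9 |
| 5.00 | 76.5 | 1.6 |

oak run (percent of the substrate charged)

| time / s | target / % | substrate / % |
|---|---|---|
| 10.0 | 22.7 | 52.7 |
| 20.0 | 37.5 | 43.0 |
| 40.0 | 57.5 | 24.4 |
| 60.0 | 67.9 | 14.5 |

(each reading ± 1 percentage point)

- the flask with the highest amount of target, in percent of the substrate charged ("all alike" if they lie within 1.5 percentage points) (ochre / red / amber / grey / all alike)
- final target, as a percentage of the substrate charged, in ochre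
- final target, as a percentage of the substrate charged, in red
- final target, as a percentage of the substrate charged, in amber
- final target, as a percentage of the substrate charged, in grey

- the numbers in the tables scatter with a standard deviation of 1 percentage point

I build the flask one process at a time. The main step, substrate plus partner to target, keeps substrate and target summing to the charge, and the leftover denies it. So I add a fast reversible hold on substrate. Oak asks for one: its leftover falls from 24.6 % at 10.0 s to 17.6 % at 60.0 s, a drop of 7 points against a scatter of 1 point, so part of what vanished returns.

A hold shifts the timing, not the end. Last comes a drain out of the hold, first order in the substrate pool, against a main step that is pseudo-first-order with its rate proportional to c(partner). Target per drained substrate is then c(partner) divided by a constant. Birch's last reading has substrate at 1.6 %, so I count its leftover as drained: target per leftover is 3.49 at a mean c(partner) of 99.5 mM, which gives 28.5 mM. I call this κ, the break-even partner concentration, where both branches run equally. Oak, with its hold subtracted at the first reading's ratio to substrate, gives 32.3 mM.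

So I watch c(partner) while substrate is present. Where partner is charged at the start, it starts at 114 mM, above κ, and slow substrate costs time, not share. Red differs: at mid-feed c(partner) is 57.0 mM before any use, a share of 66.7 %, and earlier it is lower, so my own reckoning puts red below that.

The forecast differs on red. It gives grey 76.5 %, red 74.5 %, amber 68 % and ochre 59 %, on the ground that “Dosing therefore cannot avoid the burst”.

The flasks give grey 76.7 %, amber 68.9 %, ochre 61.6 % and red 53.5 %, so grey leads as forecast, and red stands 21 points under the forecast.

    intermediate A → intermediate B (k = 0.0128 s⁻¹)
    intermediate B → side product (k = 0.541 s⁻¹)
    substrate ⇌ intermediate A (K = 0.350, k = 0.699 s⁻¹)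
    substrate + partner → target (k = 0.159 L mol⁻¹ s⁻¹)

Red ends with 1.29 target per side product, which through κ means an effective c(partner) of 36.6 mM, below the mid-feed figure. The gap of 23 points between grey and red drops to 2.5 points in the run without the return of intermediate A to substrate, and to 11 points in the run without the path from intermediate A to intermediate B, so the two act together.

Take grey's neighbour at 15 mM of substrate, equivalents held: its charged c(partner) of 45.0 mM gives by κ a target share of 61.2 %, so the mean c(partner), reckoned as in birch with half of that share taken from the partner, is 40.4 mM, and κ gives 1.42 target per side product. That flask gives 53.9 % against 36.9 %, a ratio of 1.46.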